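A model can pass through every reading and still be wrong about X at 12 min, for the readings stop at 6.00 min and the question lies beyond them.

| setting | winter | noon | epsilon | delta | alpha |
|---|---|---|---|---|---|
| J | 0.20 M | 0.20 M | 0.20 M | 0.20 M | 0.20 M |
| E | 0.15 M | 0.93 M | 0.100 M | 0.800 M | 0.600 M |
| remark | run made earlier | run made earlier |  |  |  |
| time |  |  | 12 min | 12 min | 12 min |

| run | time / min | X / % | D / % |
|---|---|---|---|
| winter | 1.33 | 7.4 | 17.2 |
| winter | 2.50 | 7.1 | 16.6 |
| winter | 4.00 | 5.3 | 16.0 |
| winter | 5.00 | 5.7 | 15.3 |
| winter | 6.00 | 3.8 | 14.5 |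
| noon | 0.500 | 26.0 | 21.6 |
| noon | 0.833 | 23.6 | 21.2 |
| noon | 1.50 | 14.9 | 16.9 |
| noon | 3.00 | 6.2 | 9.9 |
| noon | 6.00 | 2.4 | 5.5 |

(each reading ± 0.5 percentage points)

- which of these holds the largest part of the J at the end of epsilon (Ul / D / X / J / Z)
- which of these holds the largest part of the J at the end of delta (Ul / D / X / J / Z)
- which of these holds the largest part of the J at the end of alpha (Ul / D / X / J / Z)
- how much X is there at the end of epsilon, in percent of the J charged



Two chemists dispute X at the end of epsilon. The first says X fades on a steady clock. In the winter run it falls from 7.4% at 1.33 min to 3.8% at 6.00 min, so it halves in 4.86 min. This fading half-life, the time X takes to halve on its way down, is a reading and carries the scatter. Carried on to 12 min, it puts the winter run at 1.61%. For epsilon, with less E, she starts X lower, at 3.5%, and lets it fall more slowly, which is how the forecast reaches 1.2%.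

The second says X stays tied to D. In the winter run, X is a quarter of D at the last reading, and D takes 19.0 min to halve, longer than 4.86 min. He takes the answer of the fit of the main steps alone for epsilon, 3.53%.

The forecast names J for epsilon, Ul for delta and Ul for alpha: “Material therefore tends to go all the way to Ul while much J stays untouched.”

The simulation gives X 0.930% in epsilon, where J holds 62.6%. Ul holds 36.5% in delta and Ul holds 25.2% in alpha, each the largest in its flask of the species asked about. The forecast stands on all four.

    J + E ⇌ Q + D (K = 0.790, k = 0.0460 /M/s)
    D + E ⇌ Q + X (K = 0.690, k = 0.120 /M/s)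
    X + E ⇌ Q + Z (K = 22.0, k = 0.0380 /M/s)
    Z + E ⇌ Q + Ul (K = 2.60, k = 0.0270 /M/s)
    D → Ry (k = 0.00360 /s)
    E → G (k = 5.20 × 10⁻⁶ /s)
    D ⇌ Qi (K = 0.100, k = 0.00130 /s)

In epsilon X goes from 2.67% at 6.00 min to 0.930% at 12.0 min, halving in 3.95 min, less than the winter 4.86 min. The relaxation half-life of D + E and Q + X by that step alone, 0.626 min at the end of epsilon, is shorter than this fading and short against 12 min, a quasi-equilibrium in which X fades on a slower clock than its own step. In delta X goes from 3.29% to 1.79% over the same interval, halving in 6.82 min. The second chemist's level of X is passed in the neighbour of epsilon charged with 0.050 M of J, just below the 0.0517 M at which the answer has moved by 5 points, and there X stands at 6.12%.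

The data are calculated on assumed constants, noise included.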